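**Retrosynthetic overview**
1. Target 32 ⇐ primary alcohol 30 (CH2OH → CO2H → CO2Me last) ⇐ Wharton transposition of epoxy aldehyde 27 ⇐ Sharpless epoxidation of tetrasubstituted allylic alcohol 25, which sets cyclohexane C1. The exocyclic methylene stays masked until the peroxide is in place.
2. 1,2-Dioxane 24 ⇐ 6-exo SN2 of a C6 tertiary hydroperoxide on the C3 mesylate (inversion) ⇐ Isayama–Mukaiyama peroxidation of the 1,1-disubstituted alkene of 21.
3. C2–C3 bond and both side-chain stereocentres ⇐ Evans syn-aldol of propionimide 15 with aldehyde 14 (the key fragment union).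
4. Aldehyde 14 ⇐ B-alkyl Suzuki coupling of diene 6 with bromo ester 10; 6 ⇐ enol triflate 3 ⇐ 2,2-dimethylcyclohexanone 1.
5. Ring order: the cyclohexane is bought in 1; the 1,2-dioxane is closed in step 15; a transient oxirane (step 17) is reopened in step 19.

Assumption: the target is exactly the SMILES given, i.e. methyl (2S)-2-[(3S,6R)-6-{2-[(1S)-1-hydroxy-2,2-dimethyl-6-methylidenecyclohexyl]ethyl}-6-methyl-1,2-dioxan-3-yl]propanoate. Dioxane atoms are numbered as in this name throughout (C3 carries the propanoate-derived chain, C6 the methyl). TBS = tert-butyldimethylsilyl, TBDPS = tert-butyldiphenylsilyl.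

C6 of the dioxane is formed without facial control in step 14, so 22 and 23 are about 1:1 mixtures at C6. The ring closure in step 15 therefore gives two 3,6-diastereomeric dioxanes; only 24 is carried on (at most about half of the material), and the other diastereomer is discarded at the chromatography of step 15. The route has not been run; selectivities are expectations from precedent.

**Step 1**
Reactants: 1 2,2-dimethylcyclohexan-1-one
Product: 2 methyl 3,3-dimethyl-2-oxocyclohexane-1-carboxylate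
Conditions: NaH (2.2 equiv), (MeO)2CO, THF, reflux; then aq. HCl
Reagents that add atoms: dimethyl carbonate, COC(=O)OC
Why: Claisen-type C-acylation of the ketone enolate, which can only form at the one α-carbon that bears hydrogens, so the ester carbon (later the exocyclic CH2) enters at future ring C2.

**Step 2**
Reactants: 2 methyl 3,3-dimethyl-2-oxocyclohexane-1-carboxylate
Product: 3 methyl 3,3-dimethyl-2-(trifluoromethanesulfonyloxy)cyclohex-1-ene-1-carboxylate
Conditions: Tf2O, i-Pr2NEt, CH2Cl2, −78 °C → 0 °C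
Reagents that add atoms: trifluoromethanesulfonic anhydride, O=S(=O)(OS(=O)(=O)C(F)(F)F)C(F)(F)F
Why: O-sulfonylation of the β-keto ester enol (enol triflate formation), enolisation being possible only toward the ester-bearing carbon.

**Step 3**
Reactants: 3 methyl 3,3-dimethyl-2-(trifluoromethanesulfonyloxy)cyclohex-1-ene-1-carboxylate
Product: 4 methyl 2-ethenyl-3,3-dimethylcyclohex-1-ene-1-carboxylate
Conditions: CH2=CHSnBu3, Pd(PPh3)4 (5 mol %), LiCl, THF, 65 °C
Reagents that add atoms: tributyl(vinyl)stannane, C=C[Sn](CCCC)(CCCC)CCCC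
Why: Stille coupling of an electron-poor β-acyl enol triflate, with a vinyl group small enough to be placed beside the quaternary carbon.

**Step 4**
Reactants: 4 methyl 2-ethenyl-3,3-dimethylcyclohex-1-ene-1-carboxylate
Product: 5 (2-ethenyl-3,3-dimethylcyclohex-1-en-1-yl)methanol
Conditions: i-Bu2AlH (2.5 equiv), CH2Cl2, −78 °C → 0 °C; aq. potassium sodium tartrate work-up
Reagents that add atoms: none
Why: 1,2-hydride reduction of the conjugated ester (i-Bu2AlH reduction) gives the primary allylic alcohol without touching the diene.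

**Step 5**
Reactants: 5 (2-ethenyl-3,3-dimethylcyclohex-1-en-1-yl)methanol
Product: 6 tert-butyl[(2-ethenyl-3,3-dimethylcyclohex-1-en-1-yl)methoxy]dimethylsilane
Conditions: TBSCl, imidazole, DMF, rt
Reagents that add atoms: tert-butyldimethylsilyl chloride, CC(C)(C)[Si](C)(C)Cl
Why: silyl ether protection of the primary allylic alcohol, so that the hydroxyl and the tetrasubstituted alkene are carried inert up to the late epoxidation.

**Step 6**
Reactants: 7 tert-butyl acetate; 8 2,3-dibromoprop-1-ene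
Product: 10 tert-butyl 4-bromopent-4-enoate, via lithium enolate 9 (not isolated)
Conditions: LiN(i-Pr)2, THF, −78 °C; then 8, −78 °C → rt
Reagents that add atoms: none
Why: ester enolate alkylation (SN2) at the allylic C–Br bond, the vinylic bromide being inert to the enolate.

**Step 7**
Reactants: 6 tert-butyl[(2-ethenyl-3,3-dimethylcyclohex-1-en-1-yl)methoxy]dimethylsilane; 10 tert-butyl 4-bromopent-4-enoate
Product: 12 tert-butyl 6-(2-{[(tert-butyldimethylsilyl)oxy]methyl}-6,6-dimethylcyclohex-1-en-1-yl)-4-methylidenehexanoate, via alkylborane 11 (not isolated)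
Conditions: 9-BBN, THF, 0 °C → rt; then 10, PdCl2(dppf) (5 mol %), aq. K3PO4, DMF, 50 °C
Reagents that add atoms: none
Why: anti-Markovnikov hydroboration of the only monosubstituted alkene (the tetrasubstituted ring alkene does not react with 9-BBN) followed by B-alkyl Suzuki–Miyaura coupling with the 2-bromoalkene, which installs the 1,1-disubstituted alkene needed for peroxidation.

**Step 8**
Reactants: 12 tert-butyl 6-(2-{[(tert-butyldimethylsilyl)oxy]methyl}-6,6-dimethylcyclohex-1-en-1-yl)-4-methylidenehexanoate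
Product: 13 6-(2-{[(tert-butyldimethylsilyl)oxy]methyl}-6,6-dimethylcyclohex-1-en-1-yl)-4-methylidenehexan-1-ol
Conditions: LiAlH4, Et2O, 0 °C
Reagents that add atoms: none
Why: hydride reduction of the ester to the primary alcohol, with silyl ether and isolated alkenes inert.

**Step 9**
Reactants: 13 6-(2-{[(tert-butyldimethylsilyl)oxy]methyl}-6,6-dimethylcyclohex-1-en-1-yl)-4-methylidenehexan-1-ol
Product: 14 6-(2-{[(tert-butyldimethylsilyl)oxy]methyl}-6,6-dimethylcyclohex-1-en-1-yl)-4-methylidenehexanal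
Conditions: (n-Pr4N)RuO4 (5 mol %), NMO, 4 Å MS, CH2Cl2, rt
Reagents that add atoms: none
Why: Ley–Griffith oxidation stops at the aldehyde under neutral conditions and leaves both alkenes and the silyl ether alone.

**Step 10**
Reactants: 15 (4S)-4-benzyl-3-propanoyl-1,3-oxazolidin-2-one; 14 6-(2-{[(tert-butyldimethylsilyl)oxy]methyl}-6,6-dimethylcyclohex-1-en-1-yl)-4-methylidenehexanal
Product: 18 (4S)-4-benzyl-3-[(2S,3R)-8-(2-{[(tert-butyldimethylsilyl)oxy]methyl}-6,6-dimethylcyclohex-1-en-1-yl)-3-hydroxy-2-methyl-6-methylideneoctanoyl]-1,3-oxazolidin-2-one, via dibutylboron Z-enolate 16 (not isolated), via dibutylboron aldolate 17 (not isolated)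
Conditions: 15, Bu2BOTf, i-Pr2NEt, CH2Cl2, 0 °C; then 14, −78 °C → 0 °C; then pH 7 buffer, MeOH, 30% H2O2, 0 °C
Reagents that add atoms: none
Why: intermolecular Evans syn-aldol reaction in which the Z-boron enolate reacts through a Zimmerman–Traxler chair on the face away from the benzyl group, fixing C2 as (S) (kept to the end) and the carbinol carbon as (R) (to be inverted in step 15).

**Step 11**
Reactants: 18 (4S)-4-benzyl-3-[(2S,3R)-8-(2-{[(tert-butyldimethylsilyl)oxy]methyl}-6,6-dimethylcyclohex-1-en-1-yl)-3-hydroxy-2-methyl-6-methylideneoctanoyl]-1,3-oxazolidin-2-one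
Product: 19 (2R,3R)-8-(2-{[(tert-butyldimethylsilyl)oxy]methyl}-6,6-dimethylcyclohex-1-en-1-yl)-2-methyl-6-methylideneoctane-1,3-diol
Conditions: LiBH4, MeOH (1 equiv), THF, 0 °C
Reagents that add atoms: none
Why: reductive cleavage of the N-acyl oxazolidinone takes the carbonyl to the alcohol level (no stereocentre touched, descriptor at C2 changes by CIP only), so that the later C3 sulfonate has no β-carbonyl and cannot undergo E1cB elimination.

**Step 12**
Reactants: 19 (2R,3R)-8-(2-{[(tert-butyldimethylsilyl)oxy]methyl}-6,6-dimethylcyclohex-1-en-1-yl)-2-methyl-6-methylideneoctane-1,3-diol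
Product: 20 (2R,3R)-1-[(tert-butyldiphenylsilyl)oxy]-8-(2-{[(tert-butyldimethylsilyl)oxy]methyl}-6,6-dimethylcyclohex-1-en-1-yl)-2-methyl-6-methylideneoctan-3-ol
Conditions: TBDPSCl, imidazole, CH2Cl2, 0 °C
Reagents that add atoms: tert-butyldiphenylsilyl chloride, CC(C)(C)[Si](Cl)(c1ccccc1)c1ccccc1
Why: selective silylation of the primary over the secondary hydroxyl with a bulky silyl chloride gives a group that outlasts the later removal of the allylic TBS ether.

**Step 13**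
Reactants: 20 (2R,3R)-1-[(tert-butyldiphenylsilyl)oxy]-8-(2-{[(tert-butyldimethylsilyl)oxy]methyl}-6,6-dimethylcyclohex-1-en-1-yl)-2-methyl-6-methylideneoctan-3-ol
Product: 21 (2R,3R)-1-[(tert-butyldiphenylsilyl)oxy]-8-(2-{[(tert-butyldimethylsilyl)oxy]methyl}-6,6-dimethylcyclohex-1-en-1-yl)-2-methyl-6-methylideneoctan-3-yl methanesulfonate
Conditions: MsCl, Et3N, CH2Cl2, 0 °C
Reagents that add atoms: methanesulfonyl chloride, CS(=O)(=O)Cl
Why: sulfonylation of the secondary alcohol with retention turns C3 into the electrophile for the ring closure.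

**Step 14**
Reactants: 21 (2R,3R)-1-[(tert-butyldiphenylsilyl)oxy]-8-(2-{[(tert-butyldimethylsilyl)oxy]methyl}-6,6-dimethylcyclohex-1-en-1-yl)-2-methyl-6-methylideneoctan-3-yl methanesulfonate
Product: 22 (2R,3R,6RS)-1-[(tert-butyldiphenylsilyl)oxy]-8-(2-{[(tert-butyldimethylsilyl)oxy]methyl}-6,6-dimethylcyclohex-1-en-1-yl)-2,6-dimethyl-6-[(triethylsilyl)peroxy]octan-3-yl methanesulfonate
Conditions: Co(thd)2 [bis(2,2,6,6-tetramethylheptane-3,5-dionato)cobalt] (10 mol %), O2 (1 atm), Et3SiH, 1,2-dichloroethane, rt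
Reagents that add atoms: dioxygen, O=O; triethylsilane, CC[SiH](CC)CC
Why: Isayama–Mukaiyama hydroperoxysilylation, in which cobalt hydride hydrogen-atom transfer to the terminal CH2 gives the tertiary radical that traps O2 (Markovnikov); the hindered tetrasubstituted ring alkene is far slower, and the new C6 centre forms without facial control (about 1:1).

**Step 15**
Reactants: 22 (2R,3R,6RS)-1-[(tert-butyldiphenylsilyl)oxy]-8-(2-{[(tert-butyldimethylsilyl)oxy]methyl}-6,6-dimethylcyclohex-1-en-1-yl)-2,6-dimethyl-6-[(triethylsilyl)peroxy]octan-3-yl methanesulfonate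
Product: 24 (3S,6S)-3-{(2R)-1-[(tert-butyldiphenylsilyl)oxy]propan-2-yl}-6-[2-(2-{[(tert-butyldimethylsilyl)oxy]methyl}-6,6-dimethylcyclohex-1-en-1-yl)ethyl]-6-methyl-1,2-dioxane, via hydroperoxide 23 (not isolated)
Conditions: K2CO3 (cat.), MeOH, 0 °C; then solvent exchange, KOt-Bu, 18-crown-6, THF, 0 °C; silica gel chromatography
Reagents that add atoms: none
Why: methanolysis of the O–Si bond and intramolecular 6-exo-tet SN2 alkylation of the tertiary peroxide anion at the mesylate invert C3 to (S); the two ring diastereomers that arise from the C6 mixture differ in their 3,6-relationship and are separated on silica, leaving 24, whose C6 has the target's arrangement (the S descriptor here is only a CIP priority change).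

**Step 16**
Reactants: 24 (3S,6S)-3-{(2R)-1-[(tert-butyldiphenylsilyl)oxy]propan-2-yl}-6-[2-(2-{[(tert-butyldimethylsilyl)oxy]methyl}-6,6-dimethylcyclohex-1-en-1-yl)ethyl]-6-methyl-1,2-dioxane
Product: 25 [2-(2-{(3S,6S)-3-[(2R)-1-[(tert-butyldiphenylsilyl)oxy]propan-2-yl]-6-methyl-1,2-dioxan-6-yl}ethyl)-3,3-dimethylcyclohex-1-en-1-yl]methanol
Conditions: PPTS, MeOH, rt
Reagents that add atoms: none
Why: acid-catalysed methanolysis removes the primary allylic TBS ether far faster than the TBDPS ether, and the dioxane tolerates mild acid.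

**Step 17**
Reactants: 25 [2-(2-{(3S,6S)-3-[(2R)-1-[(tert-butyldiphenylsilyl)oxy]propan-2-yl]-6-methyl-1,2-dioxan-6-yl}ethyl)-3,3-dimethylcyclohex-1-en-1-yl]methanol
Product: 26 [(1S,6S)-6-(2-{(3S,6R)-3-[(2R)-1-[(tert-butyldiphenylsilyl)oxy]propan-2-yl]-6-methyl-1,2-dioxan-6-yl}ethyl)-5,5-dimethyl-7-oxabicyclo[4.1.0]heptan-1-yl]methanol
Conditions: Ti(Oi-Pr)4, L-(+)-diethyl tartrate, t-BuOOH, 4 Å MS, CH2Cl2, −20 °C
Reagents that add atoms: tert-butyl hydroperoxide, CC(C)(C)OO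
Why: Sharpless asymmetric epoxidation under reagent control (same facial sense as geraniol → (2S,3S)-2,3-epoxygeraniol) makes the tether-bearing oxirane carbon (S), which becomes cyclohexane C1 of the target.

**Step 18**
Reactants: 26 [(1S,6S)-6-(2-{(3S,6R)-3-[(2R)-1-[(tert-butyldiphenylsilyl)oxy]propan-2-yl]-6-methyl-1,2-dioxan-6-yl}ethyl)-5,5-dimethyl-7-oxabicyclo[4.1.0]heptan-1-yl]methanol
Product: 27 (1R,6S)-6-(2-{(3S,6R)-3-[(2R)-1-[(tert-butyldiphenylsilyl)oxy]propan-2-yl]-6-methyl-1,2-dioxan-6-yl}ethyl)-5,5-dimethyl-7-oxabicyclo[4.1.0]heptane-1-carbaldehyde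
Conditions: (n-Pr4N)RuO4 (5 mol %), NMO, 4 Å MS, CH2Cl2, 0 °C → rt
Reagents that add atoms: none
Why: Ley–Griffith oxidation under neutral conditions spares the oxirane and the peroxide and gives a non-enolisable α-quaternary epoxy aldehyde (descriptor change at C1 is CIP only).

**Step 19**
Reactants: 27 (1R,6S)-6-(2-{(3S,6R)-3-[(2R)-1-[(tert-butyldiphenylsilyl)oxy]propan-2-yl]-6-methyl-1,2-dioxan-6-yl}ethyl)-5,5-dimethyl-7-oxabicyclo[4.1.0]heptane-1-carbaldehyde
Product: 29 (1S)-1-(2-{(3S,6R)-3-[(2R)-1-[(tert-butyldiphenylsilyl)oxy]propan-2-yl]-6-methyl-1,2-dioxan-6-yl}ethyl)-2,2-dimethyl-6-methylidenecyclohexan-1-ol, via hydrazone 28 (not isolated)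
Conditions: N2H4·H2O (excess), AcOH (cat.), MeOH, 0 °C → rt
Reagents that add atoms: none
Why: Wharton transposition, in which the hydrazone opens the oxirane at the carbon next to the former aldehyde and loss of N2 leaves the exocyclic CH2=, while the C–O bond at the (S)-carbinol carbon is never broken.

**Step 20**
Reactants: 29 (1S)-1-(2-{(3S,6R)-3-[(2R)-1-[(tert-butyldiphenylsilyl)oxy]propan-2-yl]-6-methyl-1,2-dioxan-6-yl}ethyl)-2,2-dimethyl-6-methylidenecyclohexan-1-ol
Product: 30 (2R)-2-[(3S,6R)-6-{2-[(1S)-1-hydroxy-2,2-dimethyl-6-methylidenecyclohexyl]ethyl}-6-methyl-1,2-dioxan-3-yl]propan-1-ol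
Conditions: HF·pyridine, pyridine, THF, 0 °C → rt
Reagents that add atoms: none
Why: buffered fluoride desilylation frees the primary alcohol without base (no Kornblum–DeLaMare cleavage of the dioxane) and without ionising the tertiary allylic alcohol.

**Step 21**
Reactants: 30 (2R)-2-[(3S,6R)-6-{2-[(1S)-1-hydroxy-2,2-dimethyl-6-methylidenecyclohexyl]ethyl}-6-methyl-1,2-dioxan-3-yl]propan-1-ol
Product: 31 (2S)-2-[(3S,6R)-6-{2-[(1S)-1-hydroxy-2,2-dimethyl-6-methylidenecyclohexyl]ethyl}-6-methyl-1,2-dioxan-3-yl]propanoic acid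
Conditions: TEMPO (cat.), PhI(OAc)2 (2.2 equiv), MeCN/H2O (pH 7 buffer), rt
Reagents that add atoms: water, O
Why: oxoammonium (TEMPO/PhI(OAc)2) oxidation takes only the primary alcohol through the aldehyde hydrate to the acid under near-neutral conditions, so the α-stereocentre, the tertiary alcohol, the alkene and the peroxide survive.

**Step 22**
Reactants: 31 (2S)-2-[(3S,6R)-6-{2-[(1S)-1-hydroxy-2,2-dimethyl-6-methylidenecyclohexyl]ethyl}-6-methyl-1,2-dioxan-3-yl]propanoic acid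
Product: 32 methyl (2S)-2-[(3S,6R)-6-{2-[(1S)-1-hydroxy-2,2-dimethyl-6-methylidenecyclohexyl]ethyl}-6-methyl-1,2-dioxan-3-yl]propanoate
Conditions: Me3SiCHN2, MeOH/toluene, 0 °C
Reagents that add atoms: (trimethylsilyl)diazomethane, C[Si](C)(C)C=[N+]=[N-]
Why: O-methylation of the carboxylic acid by the diazoalkane is base-free, so the β-peroxy ester cannot epimerise or undergo retro-oxa-Michael opening.

**Compound list**
1 | 2,2-dimethylcyclohexan-1-one | CC1(C)CCCCC1=O | starting material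
2 | methyl 3,3-dimethyl-2-oxocyclohexane-1-carboxylate | COC(=O)C1CCCC(C)(C)C1=O | intermediate
3 | methyl 3,3-dimethyl-2-(trifluoromethanesulfonyloxy)cyclohex-1-ene-1-carboxylate | COC(=O)C1=C(OS(=O)(=O)C(F)(F)F)C(C)(C)CCC1 | intermediate
4 | methyl 2-ethenyl-3,3-dimethylcyclohex-1-ene-1-carboxylate | COC(=O)C1=C(C=C)C(C)(C)CCC1 | intermediate
5 | (2-ethenyl-3,3-dimethylcyclohex-1-en-1-yl)methanol | OCC1=C(C=C)C(C)(C)CCC1 | intermediate
6 | tert-butyl[(2-ethenyl-3,3-dimethylcyclohex-1-en-1-yl)methoxy]dimethylsilane | CC(C)(C)[Si](C)(C)OCC1=C(C=C)C(C)(C)CCC1 | intermediate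
7 | tert-butyl acetate | CC(=O)OC(C)(C)C | starting material
8 | 2,3-dibromoprop-1-ene | C=C(Br)CBr | starting material
9 | lithium 1-tert-butoxyethen-1-olate (lithium enolate of 7, not isolated) | [Li]OC(=C)OC(C)(C)C | intermediate
10 | tert-butyl 4-bromopent-4-enoate | C=C(Br)CCC(=O)OC(C)(C)C | intermediate
11 | 9-[2-(2-{[(tert-butyldimethylsilyl)oxy]methyl}-6,6-dimethylcyclohex-1-en-1-yl)ethyl]-9-borabicyclo[3.3.1]nonane (not isolated) | CC(C)(C)[Si](C)(C)OCC1=C(CCB2C3CCCC2CCC3)C(C)(C)CCC1 | intermediate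
12 | tert-butyl 6-(2-{[(tert-butyldimethylsilyl)oxy]methyl}-6,6-dimethylcyclohex-1-en-1-yl)-4-methylidenehexanoate | CC(C)(C)[Si](C)(C)OCC1=C(CCC(=C)CCC(=O)OC(C)(C)C)C(C)(C)CCC1 | intermediate
13 | 6-(2-{[(tert-butyldimethylsilyl)oxy]methyl}-6,6-dimethylcyclohex-1-en-1-yl)-4-methylidenehexan-1-ol | CC(C)(C)[Si](C)(C)OCC1=C(CCC(=C)CCCO)C(C)(C)CCC1 | intermediate
14 | 6-(2-{[(tert-butyldimethylsilyl)oxy]methyl}-6,6-dimethylcyclohex-1-en-1-yl)-4-methylidenehexanal | CC(C)(C)[Si](C)(C)OCC1=C(CCC(=C)CCC=O)C(C)(C)CCC1 | intermediate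
15 | (4S)-4-benzyl-3-propanoyl-1,3-oxazolidin-2-one | CCC(=O)N1[C@@H](Cc2ccccc2)COC1=O | starting material
16 | (Z)-dibutylboron enolate of 15 (not isolated) | C/C=C(\OB(CCCC)CCCC)N1[C@@H](Cc2ccccc2)COC1=O | intermediate
17 | O-dibutylboryl aldolate of 18 (not isolated) | CC(C)(C)[Si](C)(C)OCC1=C(CCC(=C)CC[C@H]([C@H](C)C(=O)N2[C@@H](Cc3ccccc3)COC2=O)OB(CCCC)CCCC)C(C)(C)CCC1 | intermediate
18 | (4S)-4-benzyl-3-[(2S,3R)-8-(2-{[(tert-butyldimethylsilyl)oxy]methyl}-6,6-dimethylcyclohex-1-en-1-yl)-3-hydroxy-2-methyl-6-methylideneoctanoyl]-1,3-oxazolidin-2-one | CC(C)(C)[Si](C)(C)OCC1=C(CCC(=C)CC[C@H]([C@H](C)C(=O)N2[C@@H](Cc3ccccc3)COC2=O)O)C(C)(C)CCC1 | intermediate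
19 | (2R,3R)-8-(2-{[(tert-butyldimethylsilyl)oxy]methyl}-6,6-dimethylcyclohex-1-en-1-yl)-2-methyl-6-methylideneoctane-1,3-diol | CC(C)(C)[Si](C)(C)OCC1=C(CCC(=C)CC[C@H]([C@H](C)CO)O)C(C)(C)CCC1 | intermediate
20 | (2R,3R)-1-[(tert-butyldiphenylsilyl)oxy]-8-(2-{[(tert-butyldimethylsilyl)oxy]methyl}-6,6-dimethylcyclohex-1-en-1-yl)-2-methyl-6-methylideneoctan-3-ol | CC(C)(C)[Si](C)(C)OCC1=C(CCC(=C)CC[C@H]([C@H](C)CO[Si](c2ccccc2)(c2ccccc2)C(C)(C)C)O)C(C)(C)CCC1 | intermediate
21 | (2R,3R)-1-[(tert-butyldiphenylsilyl)oxy]-8-(2-{[(tert-butyldimethylsilyl)oxy]methyl}-6,6-dimethylcyclohex-1-en-1-yl)-2-methyl-6-methylideneoctan-3-yl methanesulfonate | CC(C)(C)[Si](C)(C)OCC1=C(CCC(=C)CC[C@H]([C@H](C)CO[Si](c2ccccc2)(c2ccccc2)C(C)(C)C)OS(C)(=O)=O)C(C)(C)CCC1 | intermediate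
22 | (2R,3R,6RS)-1-[(tert-butyldiphenylsilyl)oxy]-8-(2-{[(tert-butyldimethylsilyl)oxy]methyl}-6,6-dimethylcyclohex-1-en-1-yl)-2,6-dimethyl-6-[(triethylsilyl)peroxy]octan-3-yl methanesulfonate (about 1:1 at C6) | CC(C)(C)[Si](C)(C)OCC1=C(CCC(C)(OO[Si](CC)(CC)CC)CC[C@H]([C@H](C)CO[Si](c2ccccc2)(c2ccccc2)C(C)(C)C)OS(C)(=O)=O)C(C)(C)CCC1 | intermediate
23 | (2R,3R,6RS)-1-[(tert-butyldiphenylsilyl)oxy]-8-(2-{[(tert-butyldimethylsilyl)oxy]methyl}-6,6-dimethylcyclohex-1-en-1-yl)-6-hydroperoxy-2,6-dimethyloctan-3-yl methanesulfonate (not isolated) | CC(C)(C)[Si](C)(C)OCC1=C(CCC(C)(OO)CC[C@H]([C@H](C)CO[Si](c2ccccc2)(c2ccccc2)C(C)(C)C)OS(C)(=O)=O)C(C)(C)CCC1 | intermediate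
24 | (3S,6S)-3-{(2R)-1-[(tert-butyldiphenylsilyl)oxy]propan-2-yl}-6-[2-(2-{[(tert-butyldimethylsilyl)oxy]methyl}-6,6-dimethylcyclohex-1-en-1-yl)ethyl]-6-methyl-1,2-dioxane (C6 arranged as in the target) | CC(C)(C)[Si](C)(C)OCC1=C(CC[C@@]2(C)CC[C@@H]([C@H](C)CO[Si](c3ccccc3)(c3ccccc3)C(C)(C)C)OO2)C(C)(C)CCC1 | intermediate
25 | [2-(2-{(3S,6S)-3-[(2R)-1-[(tert-butyldiphenylsilyl)oxy]propan-2-yl]-6-methyl-1,2-dioxan-6-yl}ethyl)-3,3-dimethylcyclohex-1-en-1-yl]methanol | OCC1=C(CC[C@@]2(C)CC[C@@H]([C@H](C)CO[Si](c3ccccc3)(c3ccccc3)C(C)(C)C)OO2)C(C)(C)CCC1 | intermediate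
26 | [(1S,6S)-6-(2-{(3S,6R)-3-[(2R)-1-[(tert-butyldiphenylsilyl)oxy]propan-2-yl]-6-methyl-1,2-dioxan-6-yl}ethyl)-5,5-dimethyl-7-oxabicyclo[4.1.0]heptan-1-yl]methanol | OC[C@@]12CCCC(C)(C)[C@@]1(O2)CC[C@@]3(C)CC[C@@H]([C@H](C)CO[Si](c4ccccc4)(c4ccccc4)C(C)(C)C)OO3 | intermediate
27 | (1R,6S)-6-(2-{(3S,6R)-3-[(2R)-1-[(tert-butyldiphenylsilyl)oxy]propan-2-yl]-6-methyl-1,2-dioxan-6-yl}ethyl)-5,5-dimethyl-7-oxabicyclo[4.1.0]heptane-1-carbaldehyde | O=C[C@@]12CCCC(C)(C)[C@@]1(O2)CC[C@@]3(C)CC[C@@H]([C@H](C)CO[Si](c4ccccc4)(c4ccccc4)C(C)(C)C)OO3 | intermediate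
28 | hydrazone of 27 (not isolated) | NN=C[C@@]12CCCC(C)(C)[C@@]1(O2)CC[C@@]3(C)CC[C@@H]([C@H](C)CO[Si](c4ccccc4)(c4ccccc4)C(C)(C)C)OO3 | intermediate
29 | (1S)-1-(2-{(3S,6R)-3-[(2R)-1-[(tert-butyldiphenylsilyl)oxy]propan-2-yl]-6-methyl-1,2-dioxan-6-yl}ethyl)-2,2-dimethyl-6-methylidenecyclohexan-1-ol | C=C1CCCC(C)(C)[C@@]1(O)CC[C@@]1(C)CC[C@@H]([C@H](C)CO[Si](c2ccccc2)(c2ccccc2)C(C)(C)C)OO1 | intermediate
30 | (2R)-2-[(3S,6R)-6-{2-[(1S)-1-hydroxy-2,2-dimethyl-6-methylidenecyclohexyl]ethyl}-6-methyl-1,2-dioxan-3-yl]propan-1-ol | C=C1CCCC(C)(C)[C@@]1(O)CC[C@@]1(C)CC[C@@H]([C@H](C)CO)OO1 | intermediate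
31 | (2S)-2-[(3S,6R)-6-{2-[(1S)-1-hydroxy-2,2-dimethyl-6-methylidenecyclohexyl]ethyl}-6-methyl-1,2-dioxan-3-yl]propanoic acid | C=C1CCCC(C)(C)[C@@]1(O)CC[C@@]1(C)CC[C@@H]([C@H](C)C(=O)O)OO1 | intermediate
32 | methyl (2S)-2-[(3S,6R)-6-{2-[(1S)-1-hydroxy-2,2-dimethyl-6-methylidenecyclohexyl]ethyl}-6-methyl-1,2-dioxan-3-yl]propanoate | C=C1CCCC(C)(C)[C@@]1(O)CC[C@@]1(C)CC[C@@H]([C@H](C)C(=O)OC)OO1 | target

**Step count and risks**
Total steps: 22. Longest linear sequence: 21 (steps 1–5 and 7–22 from compound 1); step 6 is a one-step side branch.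

Steps most likely to fail:

Step 14 (cobalt-mediated peroxidation). Risks are partial reaction at the ring alkene, peroxyl-radical side reactions and, inherently, no control at C6, which costs half the material at the separation. Fallback, setting out from 21 and coming back at 23: treat 21 with Hg(OAc)2 and ethereal H2O2 in CH2Cl2 at 0 °C, an ionic Markovnikov hydroperoxymercuration that strongly prefers the unhindered 1,1-disubstituted alkene and gives the β-acetoxymercurio tertiary hydroperoxide F1. Demercuration with NaBH4 in aqueous NaOH at 0 °C then gives hydroperoxide 23, which is closed as in step 15. C6 is still unselective, but the radical chain at cobalt is avoided.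

Step 15 (SN2 at a β-branched secondary mesylate; E2 may compete). Fallback, setting out from 19 and coming back at 24: tosylate the primary hydroxyl (TsCl, pyridine, 0 °C) to the (2R,3R)-monotosylate F2. NaH in THF closes the cis-2,3-disubstituted oxetane F3 by displacement at the primary carbon (the C3–O bond is untouched). Co(thd)2/O2/Et3SiH gives the triethylsilyl peroxide F4, and K2CO3/MeOH frees the hydroperoxy oxetane F5. Lewis acid (catalytic TMSOTf or BF3·OEt2, CH2Cl2, −78 °C) then triggers 6-exo opening of the strained oxetane at C3 with inversion and delivers the dioxane primary alcohol F6. TBDPSCl/imidazole and chromatographic removal of the C6 diastereomer return to 24. The electrophile is an activated oxetane instead of a sulfonate, so no E2 pathway exists.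

Step 19 (Wharton transposition beside a dialkyl peroxide; azine or pyrazoline by-products, possible O–O reduction). Fallback, setting out from 26 and coming back at 29: I2, PPh3 and imidazole in CH2Cl2 at 0 °C convert 26 into the (1R,6S)-epoxy iodide F7. Further PPh3 in toluene at rt to 40 °C attacks iodine (halophilic attack) with anti opening of the oxirane C–O bond at the CH2I-bearing carbon, and aqueous NaHCO3 work-up releases 29. This avoids both the aldehyde and hydrazine; the exposure of the dialkyl peroxide to phosphine would have to be kept short and checked.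

**Further compounds**
F1 | step 14 | (2R,3R,6RS)-6-[(acetoxymercurio)methyl]-1-[(tert-butyldiphenylsilyl)oxy]-8-(2-{[(tert-butyldimethylsilyl)oxy]methyl}-6,6-dimethylcyclohex-1-en-1-yl)-6-hydroperoxy-2-methyloctan-3-yl methanesulfonate | CC(C)(C)[Si](C)(C)OCC1=C(CCC(C[Hg]OC(C)=O)(OO)CC[C@H]([C@H](C)CO[Si](c2ccccc2)(c2ccccc2)C(C)(C)C)OS(C)(=O)=O)C(C)(C)CCC1
F2 | step 15 | (2R,3R)-8-(2-{[(tert-butyldimethylsilyl)oxy]methyl}-6,6-dimethylcyclohex-1-en-1-yl)-3-hydroxy-2-methyl-6-methylideneoctyl 4-methylbenzenesulfonate | CC(C)(C)[Si](C)(C)OCC1=C(CCC(=C)CC[C@H]([C@H](C)COS(=O)(=O)c2ccc(C)cc2)O)C(C)(C)CCC1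
F3 | step 15 | tert-butyl[(3,3-dimethyl-2-{3-methylidene-5-[(2R,3R)-3-methyloxetan-2-yl]pentyl}cyclohex-1-en-1-yl)methoxy]dimethylsilane (cis-oxetane) | CC(C)(C)[Si](C)(C)OCC1=C(CCC(=C)CC[C@@H]2[C@H](C)CO2)C(C)(C)CCC1
F4 | step 15 | tert-butyl[(3,3-dimethyl-2-{3-methyl-5-[(2R,3R)-3-methyloxetan-2-yl]-3-[(triethylsilyl)peroxy]pentyl}cyclohex-1-en-1-yl)methoxy]dimethylsilane (C3 of the pentyl chain RS) | CC(C)(C)[Si](C)(C)OCC1=C(CCC(C)(OO[Si](CC)(CC)CC)CC[C@@H]2[C@H](C)CO2)C(C)(C)CCC1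
F5 | step 15 | tert-butyl[(2-{3-hydroperoxy-3-methyl-5-[(2R,3R)-3-methyloxetan-2-yl]pentyl}-3,3-dimethylcyclohex-1-en-1-yl)methoxy]dimethylsilane (hydroperoxide carbon RS) | CC(C)(C)[Si](C)(C)OCC1=C(CCC(C)(OO)CC[C@@H]2[C@H](C)CO2)C(C)(C)CCC1
F6 | step 15 | (2R)-2-{(3S,6S)-6-[2-(2-{[(tert-butyldimethylsilyl)oxy]methyl}-6,6-dimethylcyclohex-1-en-1-yl)ethyl]-6-methyl-1,2-dioxan-3-yl}propan-1-ol | CC(C)(C)[Si](C)(C)OCC1=C(CC[C@@]2(C)CC[C@@H]([C@H](C)CO)OO2)C(C)(C)CCC1
F7 | step 19 | (3S,6R)-3-{(2R)-1-[(tert-butyldiphenylsilyl)oxy]propan-2-yl}-6-{2-[(1R,6S)-1-(iodomethyl)-5,5-dimethyl-7-oxabicyclo[4.1.0]heptan-6-yl]ethyl}-6-methyl-1,2-dioxane | IC[C@@]12CCCC(C)(C)[C@@]1(O2)CC[C@@]3(C)CC[C@@H]([C@H](C)CO[Si](c4ccccc4)(c4ccccc4)C(C)(C)C)OO3
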